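**Strategy.** The pendant α-methyl-γ-butyrolactone is opened at its ring CH2–CH(CH3) bond. That bond is made as the C=C of a butenolide by ring-closing metathesis: the lactone carbinol carbon (bound to the pyrrolidinone carbon next to N) already carries the ring oxygen, so it can hold a methacrylate ester and a vinyl group, and loss of ethylene joins the vinyl CH to the methacrylate α-carbon. The same carbinol centre then directs hydrogenation to the cis methyl. The metathesis precursor is the finished eleven-membered keto-lactam with its cis-fused lactone, built from L-pyroglutamic acid by a lactam-enolate Michael addition/methylation on a menthyloxyfuranone, an Evans aldol–lactonization and an intramolecular Fukuyama coupling.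

Key step: step 15

Remark: compounds 7 and 13 are taken as catalogue chemicals (otherwise 7 is one step from 5-hydroxyfuran-2(5H)-one and (+)-menthol, and 13 one step from (4S)-4-benzyl-1,3-oxazolidin-2-one and butanoyl chloride).

**Step 1**
Reactants: 1 L-pyroglutamic acid
Product: 2 (2S)-N-methoxy-N-methyl-5-oxopyrrolidine-2-carboxamide
Conditions: MeNHOMe·HCl, EDC·HCl, N-methylmorpholine, CH2Cl2/DMF, 0 °C to rt
Reagents that add atoms: N,O-dimethylhydroxylamine hydrochloride, CNOC.Cl
Why: Carbodiimide amide coupling gives the Weinreb amide and should leave the C2 stereocentre untouched.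

**Step 2**
Reactants: 2 Weinreb amide
Product: 3 (2S)-1-(4-chlorobutyl)-N-methoxy-N-methyl-5-oxopyrrolidine-2-carboxamide
Conditions: NaH (1.0 equiv), Br(CH2)4Cl (3 equiv), DMF, 0 °C
Reagents that add atoms: 1-bromo-4-chlorobutane, ClCCCCBr
Why: Lactam N-alkylation (SN2); the sodium lactamate should displace bromide in preference to chloride, and one equivalent of base should not deprotonate the less acidic C–H beside the Weinreb carbonyl.

**Step 3**
Reactants: 3 N-alkylated Weinreb amide
Product: 4 (5S)-1-(4-chlorobutyl)-5-(prop-2-enoyl)pyrrolidin-2-one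
Conditions: CH2=CHMgBr, THF, −78 to 0 °C; inverse quench into cold 1 M HCl
Reagents that add atoms: vinylmagnesium bromide, C=C[Mg]Br
Why: Weinreb ketone synthesis; the chelated magnesium adduct should persist until the acidic quench, which also keeps the released hydroxylamine from adding to the enone.

**Step 4**
Reactants: 4 vinyl ketone
Product: 5 (5S)-1-(4-chlorobutyl)-5-[(1S)-1-hydroxyprop-2-en-1-yl]pyrrolidin-2-one
Conditions: NaBH4, CeCl3·7H2O, MeOH, −78 °C
Reagents that add atoms: none
Why: Luche 1,2-reduction; polar Felkin–Anh attack anti to the fully substituted, non-chelating lactam nitrogen should give the syn (1S) allylic alcohol.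

**Step 5**
Reactants: 5 allylic alcohol
Product: 6 (5S)-5-[(1S)-1-(tert-butyldiphenylsilyloxy)prop-2-en-1-yl]-1-(4-chlorobutyl)pyrrolidin-2-one
Conditions: TBDPSCl, imidazole, DMAP (cat.), DMF, 40 °C
Reagents that add atoms: tert-butyl(chloro)diphenylsilane, CC(C)(C)[Si](Cl)(c1ccccc1)c1ccccc1
Why: Silyl ether formation; this ether should survive the later acid steps and enlarges the C5 substituent that steers step 6.

**Step 6**
Reactants: 6 silyl-protected lactam; 7 (5S)-5-[(1S,2R,5S)-menthyloxy]furan-2(5H)-one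
Product: 10 Michael–methylation adduct (menthyloxy lactone on lactam C3), via lithium enolate of lactam 8 (not isolated), via lithium lactone enolate 9 (not isolated)
Conditions: LiN(iPr)2, THF, −78 °C; 7, −78 °C; MeI, DMPU, −78 to −40 °C
Reagents that add atoms: iodomethane, CI
Why: Tandem Michael addition/enolate alkylation on a chiral 5-alkoxyfuranone; the lactam enolate should react anti to its C5 substituent (3,5-trans), add to the furanone anti to the menthyloxy group, and the lactone enolate should be methylated anti to the new C–C bond, which sets three stereocentres.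

**Step 7**
Reactants: 10 menthyloxy lactone
Product: 11 dimethyl acetal methyl ester
Conditions: HC(OMe)3, MeOH, camphorsulfonic acid (cat.), 50 °C
Reagents that add atoms: methanol, CO; trimethyl orthoformate, COC(OC)OC
Why: Acid-catalysed methanolysis/transacetalization of the cyclic pseudo-ester; the orthoformate removes water and should drive the ring-opened acetal ester while releasing menthol.

**Step 8**
Reactants: 11 acetal ester
Product: 12 aldehyde methyl ester
Conditions: CF3CO2H, H2O, CH2Cl2, 0 °C; used crude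
Reagents that add atoms: water, O
Why: Acetal hydrolysis under mild aqueous acid should spare the methyl ester and silyl ether; the α-branched aldehyde is not purified, to limit epimerization.

**Step 9**
Reactants: 12 aldehyde methyl ester; 13 (4S)-4-benzyl-3-butanoyl-1,3-oxazolidin-2-one
Product: 16 cis-fused lactone imide, via dibutylboron Z-enolate 14 (not isolated), via hydroxy ester aldol adduct 15 (not isolated)
Conditions: 13, Bu2BOTf, iPr2NEt, CH2Cl2, −78 to 0 °C; 12, −78 to 0 °C; pH 7 buffer, MeOH, H2O2; then PPTS (cat.), toluene, 60 °C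
Reagents that add atoms: none
Why: Evans syn aldol through a Zimmerman–Traxler chair; the (S)-benzyl auxiliary should set the ethyl-bearing carbon (S) and the carbinol carbon (R) under reagent control, and the γ-hydroxy ester then lactonizes.

**Step 10**
Reactants: 16 lactone imide
Product: 17 S-ethyl thioester
Conditions: EtSH, n-BuLi, THF, −20 to 0 °C, short reaction time
Reagents that add atoms: ethanethiol, CCS
Why: Transthioesterification of the exocyclic imide carbonyl by LiSEt (auxiliary removal) should be much faster than SN2 at the primary chloride or attack on the lactone.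

**Step 11**
Reactants: 17 chloro thioester
Product: 18 iodo thioester
Conditions: NaI, acetone, reflux
Reagents that add atoms: sodium iodide, [Na+].[I-]
Why: Finkelstein halide exchange (SN2), driven by precipitation of NaCl.

**Step 12**
Reactants: 18 iodo thioester
Product: 20 eleven-membered keto-lactam silyl ether, via alkylzinc iodide 19 (not isolated)
Conditions: Zn dust (activated with BrCH2CH2Br, Me3SiCl), LiCl, THF, 35 °C; then slow addition to PdCl2(PPh3)2 (10 mol%), toluene/THF, 40 °C, 2 mM
Reagents that add atoms: none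
Why: Zinc insertion into the primary C–I bond, then intramolecular Fukuyama coupling (oxidative addition of zerovalent palladium into the C–S bond, transmetalation, reductive elimination), a base-free ketone synthesis that should spare the lactone, the silyl ether and the α-ethyl centre.

**Step 13**
Reactants: 20 keto-lactam silyl ether
Product: 21 keto-lactam allylic alcohol
Conditions: HF·pyridine, pyridine, THF, 0 °C to rt
Reagents that add atoms: none
Why: Fluoride desilylation under buffered, slightly acidic conditions should avoid E1cB loss of the β-acyloxy group beside the ketone.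

**Step 14**
Reactants: 21 allylic alcohol
Product: 22 methacrylate ester
Conditions: CH2=C(CH3)COCl, iPr2NEt, DMAP (cat.), CH2Cl2, 0 °C
Reagents that add atoms: 2-methylprop-2-enoyl chloride, CC(=C)C(Cl)=O
Why: DMAP-catalysed O-acylation with retention at the carbinol centre; low temperature and a hindered amine should keep the β-acyloxy ketone intact.

**Step 15**
Reactants: 22 methacrylate ester
Product: 23 butenolide (3-methylfuran-2(5H)-one on pyrrolidinone C5)
Conditions: second-generation Grubbs catalyst (10 mol%), toluene, 80 °C, 5 mM, argon purge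
Reagents that add atoms: none
Why: Olefin metathesis mechanism: the ruthenium benzylidene exchanges onto the monosubstituted vinyl group, the new alkylidene adds intramolecularly to the methacrylate C=C through a ruthenacyclobutane, and cycloreversion releases the butenolide while ethylene leaves as the second product. The closest known reaction type is the ring-closing metathesis of methacrylates of secondary allylic alcohols to 3-methylfuran-2(5H)-ones. The five-membered ring closes by formation of the C3=C4 bond of the furanone across the existing ester tether, with both alkene carbons ending inside the ring, so no 5-endo attack of an enolate or radical is needed. No new stereocentre is created; the (S) carbinol centre from step 4 is untouched and later controls the face of hydrogenation in step 16. The step needs cyclization to win over cross-metathesis and must tolerate the ketone, the lactam and two ester-type carbonyls. High dilution, the favourable ring size and the absence of any other alkene in 22 (the nitrogen side chain is already tied into the saturated eleven-membered ring) should secure this.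

**Step 16**
Reactants: 23 butenolide
Product: 24 target CNP0147860.1
Conditions: H2 (1 atm), 10% Pd/C, EtOAc, rt
Reagents that add atoms: none
Why: Heterogeneous hydrogenation; hydrogen should add to the butenolide face anti to the pyrrolidinone substituent on the carbinol carbon, placing the methyl cis to it (S), and the ketone should not be reduced.

**Compound list**

1 | L-pyroglutamic acid, (2S)-5-oxopyrrolidine-2-carboxylic acid | O=C1CC[C@H](N1)C(=O)O | starting material
2 | (2S)-N-methoxy-N-methyl-5-oxopyrrolidine-2-carboxamide | O=C1CC[C@H](N1)C(=O)N(C)OC | intermediate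
3 | (2S)-1-(4-chlorobutyl)-N-methoxy-N-methyl-5-oxopyrrolidine-2-carboxamide | ClCCCCN1C(=O)CC[C@H]1C(=O)N(C)OC | intermediate
4 | (5S)-1-(4-chlorobutyl)-5-(prop-2-enoyl)pyrrolidin-2-one | ClCCCCN1C(=O)CC[C@H]1C(=O)C=C | intermediate
5 | (5S)-1-(4-chlorobutyl)-5-[(1S)-1-hydroxyprop-2-en-1-yl]pyrrolidin-2-one | ClCCCCN1C(=O)CC[C@H]1[C@@H](O)C=C | intermediate
6 | (5S)-5-[(1S)-1-(tert-butyldiphenylsilyloxy)prop-2-en-1-yl]-1-(4-chlorobutyl)pyrrolidin-2-one | ClCCCCN1C(=O)CC[C@H]1[C@@H](O[Si](c2ccccc2)(c3ccccc3)C(C)(C)C)C=C | intermediate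
7 | (5S)-5-[(1S,2R,5S)-2-isopropyl-5-methylcyclohexyloxy]furan-2(5H)-one | CC(C)[C@H]1CC[C@H](C)C[C@@H]1O[C@H]1OC(=O)C=C1 | starting material
8 | lithium enolate of lactam 6 | ClCCCCN1C(O[Li])=CC[C@H]1[C@@H](O[Si](c2ccccc2)(c3ccccc3)C(C)(C)C)C=C | intermediate
9 | lithium lactone enolate formed by Michael addition of 8 to 7 | ClCCCCN1C(=O)[C@@H](C[C@H]1[C@@H](O[Si](c2ccccc2)(c3ccccc3)C(C)(C)C)C=C)[C@@H]4[C@@H](O[C@H]5C[C@@H](C)CC[C@@H]5C(C)C)OC(O[Li])=C4 | intermediate
10 | (3S,5S)-5-[(1S)-1-(tert-butyldiphenylsilyloxy)prop-2-en-1-yl]-1-(4-chlorobutyl)-3-[(2S,3S,4S)-2-[(1S,2R,5S)-menthyloxy]-4-methyl-5-oxooxolan-3-yl]pyrrolidin-2-one | ClCCCCN1C(=O)[C@@H](C[C@H]1[C@@H](O[Si](c2ccccc2)(c3ccccc3)C(C)(C)C)C=C)[C@@H]4[C@@H](O[C@H]5C[C@@H](C)CC[C@@H]5C(C)C)OC(=O)[C@H]4C | intermediate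
11 | methyl (2S,3S)-3-[(3S,5S)-5-[(1S)-1-(tert-butyldiphenylsilyloxy)prop-2-en-1-yl]-1-(4-chlorobutyl)-2-oxopyrrolidin-3-yl]-4,4-dimethoxy-2-methylbutanoate | ClCCCCN1C(=O)[C@@H](C[C@H]1[C@@H](O[Si](c2ccccc2)(c3ccccc3)C(C)(C)C)C=C)[C@@H]([C@H](C)C(=O)OC)C(OC)OC | intermediate
12 | methyl (2S,3S)-3-[(3S,5S)-5-[(1S)-1-(tert-butyldiphenylsilyloxy)prop-2-en-1-yl]-1-(4-chlorobutyl)-2-oxopyrrolidin-3-yl]-2-methyl-4-oxobutanoate | ClCCCCN1C(=O)[C@@H](C[C@H]1[C@@H](O[Si](c2ccccc2)(c3ccccc3)C(C)(C)C)C=C)[C@@H]([C@H](C)C(=O)OC)C=O | intermediate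
13 | (4S)-4-benzyl-3-butanoyl-1,3-oxazolidin-2-one | CCCC(=O)N1[C@@H](Cc2ccccc2)COC1=O | starting material
14 | dibutylboron (Z)-enolate of 13 | CC/C=C(\OB(CCCC)CCCC)N1[C@@H](Cc2ccccc2)COC1=O | intermediate
15 | methyl (2S,3S,4R,5S)-5-[(4S)-4-benzyl-2-oxo-1,3-oxazolidine-3-carbonyl]-4-hydroxy-2-methyl-3-[(3S,5S)-5-[(1S)-1-(tert-butyldiphenylsilyloxy)prop-2-en-1-yl]-1-(4-chlorobutyl)-2-oxopyrrolidin-3-yl]heptanoate | ClCCCCN1C(=O)[C@@H](C[C@H]1[C@@H](O[Si](c2ccccc2)(c3ccccc3)C(C)(C)C)C=C)[C@@H]([C@H](C)C(=O)OC)[C@@H](O)[C@H](CC)C(=O)N4[C@@H](Cc5ccccc5)COC4=O | intermediate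
16 | (4S)-4-benzyl-3-[(2S)-2-[(2R,3S,4S)-3-[(3S,5S)-5-[(1S)-1-(tert-butyldiphenylsilyloxy)prop-2-en-1-yl]-1-(4-chlorobutyl)-2-oxopyrrolidin-3-yl]-4-methyl-5-oxooxolan-2-yl]butanoyl]-1,3-oxazolidin-2-one | ClCCCCN1C(=O)[C@@H](C[C@H]1[C@@H](O[Si](c2ccccc2)(c3ccccc3)C(C)(C)C)C=C)[C@@H]4[C@@H](OC(=O)[C@H]4C)[C@H](CC)C(=O)N5[C@@H](Cc6ccccc6)COC5=O | intermediate
17 | S-ethyl (2S)-2-[(2R,3S,4S)-3-[(3S,5S)-5-[(1S)-1-(tert-butyldiphenylsilyloxy)prop-2-en-1-yl]-1-(4-chlorobutyl)-2-oxopyrrolidin-3-yl]-4-methyl-5-oxooxolan-2-yl]butanethioate | ClCCCCN1C(=O)[C@@H](C[C@H]1[C@@H](O[Si](c2ccccc2)(c3ccccc3)C(C)(C)C)C=C)[C@@H]4[C@@H](OC(=O)[C@H]4C)[C@H](CC)C(=O)SCC | intermediate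
18 | 4-iodobutyl analogue of 17 | ICCCCN1C(=O)[C@@H](C[C@H]1[C@@H](O[Si](c2ccccc2)(c3ccccc3)C(C)(C)C)C=C)[C@@H]4[C@@H](OC(=O)[C@H]4C)[C@H](CC)C(=O)SCC | intermediate
19 | alkylzinc iodide from 18 (4-(iodozincio)butyl on N) | I[Zn]CCCCN1C(=O)[C@@H](C[C@H]1[C@@H](O[Si](c2ccccc2)(c3ccccc3)C(C)(C)C)C=C)[C@@H]4[C@@H](OC(=O)[C@H]4C)[C@H](CC)C(=O)SCC | intermediate
20 | eleven-membered keto-lactam with all ring stereocentres of the target, carrying (1S)-1-(tert-butyldiphenylsilyloxy)prop-2-en-1-yl on the pyrrolidinone carbon next to N in place of the pendant lactone | CC[C@@H]1C(=O)CCCCN2C(=O)[C@@H](C[C@H]2[C@@H](O[Si](c3ccccc3)(c4ccccc4)C(C)(C)C)C=C)[C@@H]5[C@H]1OC(=O)[C@H]5C | intermediate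
21 | as 20 with a free (1S)-1-hydroxyprop-2-en-1-yl group | CC[C@@H]1C(=O)CCCCN2C(=O)[C@@H](C[C@H]2[C@@H](O)C=C)[C@@H]3[C@H]1OC(=O)[C@H]3C | intermediate
22 | as 21 with the (1S) hydroxyl esterified as the 2-methylprop-2-enoate | CC[C@@H]1C(=O)CCCCN2C(=O)[C@@H](C[C@H]2[C@@H](OC(=O)C(C)=C)C=C)[C@@H]3[C@H]1OC(=O)[C@H]3C | intermediate
23 | target framework with the pendant ring as (2S)-4-methyl-5-oxo-2,5-dihydrofuran-2-yl (butenolide) | CC[C@@H]1C(=O)CCCCN2C(=O)[C@@H](C[C@H]2[C@@H]3C=C(C)C(=O)O3)[C@@H]4[C@H]1OC(=O)[C@H]4C | intermediate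
24 | CNP0147860.1: eleven-membered ring ketone bridging N and C3 of a pyrrolidin-2-one, with cis-fused α-methyl-γ-lactone, ethyl group α to the ketone and (2S,4S)-4-methyl-5-oxooxolan-2-yl on pyrrolidinone C5 | CC[C@@H]1C(=O)CCCCN2C(=O)[C@@H](C[C@H]2[C@@H]2C[C@H](C)C(=O)O2)[C@@H]2[C@H]1OC(=O)[C@H]2C | target

**Totals**

Total step count: 16. Longest linear sequence: 16 steps (from 1).

**Steps most likely to fail**

Step 12. Closing an eleven-membered ring requires a transannular transmetalation; intermolecular coupling (oligomers) or protodemetalation of the alkylzinc may outrun it. The fallback sets out from 17 and makes the same C–C bond by carbonyl addition instead of acyl substitution. Fukuyama reduction (Et3SiH, 10% Pd/C, acetone, 0 °C) should give the chloro aldehyde F1. Finkelstein exchange (NaI, acetone) should give the iodo aldehyde F2. A chromium-mediated intramolecular alkyl addition (alkyl variant of the Nozaki–Hiyama–Kishi reaction: CrCl2, catalytic cobalt phthalocyanine Co(C32H16N8), DMF, high dilution) should give the macrocyclic secondary alcohol F3. Dess–Martin oxidation returns to 20.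

Step 6. The hard lithium enolate may add 1,2, or the lactone enolate may take the proton from the new tertiary C–H beside the lactam carbonyl before methyl iodide arrives, which erodes the tandem trapping. The fallback sets out from 6 and separates the two events under different activation. LiN(iPr)2 and tBuMe2SiCl (THF/DMPU, −78 °C) should give the silyl ketene N,O-acetal F4. Mukaiyama–Michael addition to 7 (Me3SiOTf cat., CH2Cl2, −78 °C, acidic work-up) should give the unmethylated adduct F5 with the same facial control. LiN(SiMe3)2 and MeI at −78 °C should methylate the more accessible lactone α-carbon anti to its neighbour and return to 10.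

Step 4. Hydride delivery may go through a competing chelated conformer, which gives poor facial selectivity or mainly the (1R) alcohol. The fallback sets out from 4. The (1R) epimer F6, obtained from that reduction, is inverted by a Mitsunobu reaction (4-nitrobenzoic acid, PPh3, diisopropyl azodicarboxylate, THF) to the (1S) 4-nitrobenzoate F7. Methanolysis (K2CO3, MeOH) returns to 5.

**Further compounds**

F1 | step 12 | (2S)-2-[(2R,3S,4S)-3-[(3S,5S)-5-[(1S)-1-(tert-butyldiphenylsilyloxy)prop-2-en-1-yl]-1-(4-chlorobutyl)-2-oxopyrrolidin-3-yl]-4-methyl-5-oxooxolan-2-yl]butanal | ClCCCCN1C(=O)[C@@H](C[C@H]1[C@@H](O[Si](c2ccccc2)(c3ccccc3)C(C)(C)C)C=C)[C@@H]4[C@@H](OC(=O)[C@H]4C)[C@H](CC)C=O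
F2 | step 12 | 4-iodobutyl analogue of F1 | ICCCCN1C(=O)[C@@H](C[C@H]1[C@@H](O[Si](c2ccccc2)(c3ccccc3)C(C)(C)C)C=C)[C@@H]4[C@@H](OC(=O)[C@H]4C)[C@H](CC)C=O
F3 | step 12 | macrocyclic secondary alcohol corresponding to 20 (carbinol in place of the ring ketone, either configuration) | CC[C@@H]1C(O)CCCCN2C(=O)[C@@H](C[C@H]2[C@@H](O[Si](c3ccccc3)(c4ccccc4)C(C)(C)C)C=C)[C@@H]5[C@H]1OC(=O)[C@H]5C
F4 | step 6 | O-(tert-butyldimethylsilyl) ketene N,O-acetal of 6 | ClCCCCN1C(O[Si](C)(C)C(C)(C)C)=CC[C@H]1[C@@H](O[Si](c2ccccc2)(c3ccccc3)C(C)(C)C)C=C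
F5 | step 6 | unmethylated Michael adduct, (3S,5S)-5-[(1S)-1-(tert-butyldiphenylsilyloxy)prop-2-en-1-yl]-1-(4-chlorobutyl)-3-[(2S,3R)-2-[(1S,2R,5S)-menthyloxy]-5-oxooxolan-3-yl]pyrrolidin-2-one | ClCCCCN1C(=O)[C@@H](C[C@H]1[C@@H](O[Si](c2ccccc2)(c3ccccc3)C(C)(C)C)C=C)[C@@H]4[C@@H](O[C@H]5C[C@@H](C)CC[C@@H]5C(C)C)OC(=O)C4
F6 | step 4 | (5S)-1-(4-chlorobutyl)-5-[(1R)-1-hydroxyprop-2-en-1-yl]pyrrolidin-2-one | ClCCCCN1C(=O)CC[C@H]1[C@H](O)C=C
F7 | step 4 | (1S)-1-[(2S)-1-(4-chlorobutyl)-5-oxopyrrolidin-2-yl]prop-2-en-1-yl 4-nitrobenzoate | ClCCCCN1C(=O)CC[C@H]1[C@@H](OC(=O)c2ccc(cc2)[N+](=O)[O-])C=C
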